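Amber puts a small charge of substrate, 0.41 M, under 0.820 M of coupling partner, twice as much.

| flask | substrate | coupling partner | remark | time |
|---|---|---|---|---|
| delta | 0.61 M | 0.82 M | run made earlier |  |
| alpha | 0.82 M | 0.82 M | run made earlier |  |
| amber | 0.41 M | 0.820 M |  | 4.0 d |
| teal | 0.41 M | 0.410 M |  | 4.0 d |

- delta (time / d: single product / %, substrate / %): 0.208: 61.9, 3.1; 0.417: 63.3, 1.6; 1.04: 62.9, 0; 2.50: 61.4, 0.4
- alpha (time / d: single product / %, substrate / %): 0.333: 60.0, 10.7; 0.833: 59.6, 9.5; 1.67: 60.0, 9.9; 2.50: 59.0, 10.2

(standard deviation of a reading: 0.5 percentage points)

- which of these holds the largest part of the substrate at the end of amber (other mono adduct / bis adduct / single product / substrate)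
- which of these holds the largest part of the substrate at the end of teal (other mono adduct / bis adduct / single product / substrate)
- single product at the end of amber, in percent of the substrate charged

Alpha is flat from its first reading, and at 1.67 d it reads substrate 9.9% and single product 60.0%. I read that as partner gone. So single product takes 66.6% of the substrate that reacted. The rest can go on to bis adduct, which holds two partners. So each substrate asks for 1.33 partner: the partner demand. Delta is a check from another run: it is charged at 1.34 equivalents, and its substrate reads 0% at 1.04 d.

Spare partner is c(coupling partner) minus the demand times c(substrate). In amber that gives 0.273 M, so substrate is the limiting reagent. In teal it is −0.137 M, so partner is limiting and I expect single product on top. For amber I lean to bis adduct and put single product below 66.6%, but I set no firm number.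

The forecast says bis adduct for amber, single product for teal, and 45% single product, within 30% to 63%: “over 4 days single falls from 65 to about 45”.

The flask gives bis adduct, single product and 37.4%, so the forecast's number is 7.6 percentage points too high.

    coupling partner + other mono adduct → bis adduct (k = 0.00533 M⁻¹ min⁻¹)
    coupling partner + single product → bis adduct (k = 0.0160 M⁻¹ min⁻¹)
    substrate + coupling partner → single product (k = 0.0357 M⁻¹ min⁻¹)
    substrate + coupling partner → other mono adduct (k = 0.0128 M⁻¹ min⁻¹)
    crystals ⇌ single product, rate k5*(cs5 - [single product]) while solid is left; crystals form when [single product] > cs5 (solubility = 5.60 mM, k = 0.0479 min⁻¹)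
    single product ⇌ isomer of the product (K = 0.466, k = 0.00261 min⁻¹)

Amber ends with 0.156 M of partner, less than the spare 0.273 M, so it has drawn 0.117 M beyond the demand. By the path to bis adduct alone, with partner as charged, dissolved single product in amber has a half-life of 0.88 h, short against 4.0 d, yet at the end crystals still hold 36.1% and dissolved single product is made 1.00 times as fast as it is used. A neighbour of amber charged with 1.0 M of substrate has a spare of −0.514 M, so I expect partner limiting. It ends with partner at 0%, substrate at 24.2% and single product at 51.1%.

(The data were computed with constants of no real substance; the scatter is artificial.)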